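The ring atoms are numbered C1 (C=O), C2=C3, C4 (CHOH), C5, C6 (quaternary C–OH), and the side chain C1′, C2′. The ring is cut into acrylonitrile (C1–C3) and a C4–C6 unit held as a 6-methoxy-dihydropyranone whose ring oxygen is the C2′ oxygen. The key step uses the 1,4-placement of the C1 and C4 oxygens on the cyclohexenone ring and the 1,3-placement of the C6 and C2′ oxygens: titanocene-mediated reductive umpolung makes C4, then C6, nucleophilic, so C3–C4 and C1–C6 form in one operation. The temporary oxane ring relays C2′ to C6 through a bridged bicycle; hydrolysis releases the 2-hydroxy-1,4-dione.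

Key step: step 4

Remark 1: (R)-BINOL is written for step 3 on the usual facial sense of this catalyst with unbranched aliphatic aldehydes; should the first run give the (R)-carbinol, the (S)-ligand is used and nothing else changes.
Remark 2: 1, 2, 5 and 8 are taken as commercial.

Step 1
Reactants: 1 1,1-dimethoxyethene; 2 acetyl chloride
Product: 3 4,4-dimethoxybut-3-en-2-one
Conditions: Et3N, Et2O, 0 °C to rt
Reagents that add atoms: none
Why: C-acylation of the electron-rich ketene acetal by the acid chloride (enol-ether acylation), with Et3N taking up HCl, should give the push-pull enone; no stereocentre is formed.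

Step 2
Reactants: 3 4,4-dimethoxybut-3-en-2-one
Product: 4 1,1-dimethoxy-3-(trimethylsilyloxy)buta-1,3-diene
Conditions: LiN(iPr)2 (LDA), THF, −78 °C; TMSCl
Reagents that add atoms: chlorotrimethylsilane, C[Si](C)(C)Cl
Why: Kinetic enolisation of the only enolisable position (the acetyl methyl) and O-silylation (silyl enol ether formation) should give the 2-silyloxy diene; no stereocentre is formed.

Step 3
Reactants: 4 1,1-dimethoxy-3-(trimethylsilyloxy)buta-1,3-diene; 5 (9Z)-hexadec-9-enal
Product: 7 (2S)-6-methoxy-2-[(8Z)-pentadec-8-en-1-yl]-2,3-dihydro-4H-pyran-4-one, via silyl aldol adduct 6 (not isolated)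
Conditions: (R)-BINOL (20 mol %), Ti(OiPr)4 (20 mol %), 4 Å MS, Et2O, −20 °C; then TFA (cat.), CH2Cl2, 0 °C
Reagents that add atoms: none
Why: A titanium–BINOL-catalysed Mukaiyama aldol addition of the enol silane terminus to the aldehyde should set C2′ as S under catalyst control of the aldehyde face, and acid then closes the freed hydroxyl onto the ketene acetal carbon (6-endo oxa-Michael addition) with loss of methanol.

Step 4
Reactants: 7 (2S)-6-methoxy-2-[(8Z)-pentadec-8-en-1-yl]-2,3-dihydro-4H-pyran-4-one; 8 acrylonitrile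
Product: 12 (2R)-2-hydroxy-2-[(2S,10Z)-2-hydroxyheptadec-10-en-1-yl]cyclohexane-1,4-dione, via ketonitrile 9 (not isolated), via bridged hydroxy imine 10 (not isolated), via bridged ketal ketone 11 (not isolated)
Conditions: Cp2TiCl2 (20 mol %), Zn dust, Et3N·HCl, THF, 35 °C; then 0.5 M HCl, THF, 0 °C
Reagents that add atoms: water, O
Why: Proposed new method: zinc reduces Cp2TiCl2 to trivalent titanium, which reduces the ketone-bound enone of 7 by one electron to a titanium enolate whose C4 radical (flanked by the ring oxygen and OMe) adds to the CH2 terminus (C3) of acrylonitrile; a second electron and protons give 9, a second ketyl-type reduction at C6 closes onto the nitrile carbon C1 to give 10, and aqueous acid hydrolyses the imine and then the bridgehead ketal. The closest known reaction types are the titanocene-catalysed reductive umpolung coupling of enones and chromones with acrylonitrile and the titanocene-catalysed reductive ketone–nitrile (acyloin-type) cyclisation, merged here in one pot on a 6-alkoxy dihydropyranone. The carbocycle closes in 6-exo-dig mode (ketyl carbon onto C≡N) across the 1,3-diaxial positions of the oxane chair, giving a 2-oxabicyclo[3.3.1]nonane. C6 is the only new stereocentre that survives: the bridge can form only with the C6–C1 bond axial and the pentadecenyl group equatorial (exo), so C2′ (S) fixes C6 as R, while the C4 ketal centre (set by axial attack, chain trans to the side chain) is erased on hydrolysis. The step needs C4, not C6, to meet acrylonitrile first, which the vinylogous carbonate secures because reduction of the enone places spin at its β-carbon; it also needs 9 to cyclise before it loses methanol, which the buffered, silyl-chloride-free medium is meant to favour.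

Step 5
Reactants: 12 (2R)-2-hydroxy-2-[(2S,10Z)-2-hydroxyheptadec-10-en-1-yl]cyclohexane-1,4-dione
Product: 13 (2R,4R)-2,4-dihydroxy-2-[(2S,10Z)-2-hydroxyheptadec-10-en-1-yl]cyclohexan-1-one
Conditions: Et2BOMe, NaBH4, THF/MeOH (4:1), −78 °C; then AcOH, MeOH co-evaporation
Reagents that add atoms: none
Why: Narasaka–Prasad reduction: the diethylboron alkoxide of the C6 hydroxyl should chelate the 1,3-related, unhindered C4 ketone (the neopentylic C1 ketone is left), and hydride attacks opposite the chelate bridge to give the cis-1,3-diol, which sets the C4 centre (R in 13, the S centre of 16).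

Step 6
Reactants: 13 (2R,4R)-2,4-dihydroxy-2-[(2S,10Z)-2-hydroxyheptadec-10-en-1-yl]cyclohexan-1-one
Product: 16 (4S,6R)-4,6-dihydroxy-6-[(2S,10Z)-2-hydroxyheptadec-10-en-1-yl]cyclohex-2-en-1-one, via tetrakis-TMS enol ether 14 (not isolated), via tris-TMS enone 15 (not isolated)
Conditions: TMSOTf, Et3N, CH2Cl2, −20 to 0 °C; Pd(OAc)2, MeCN, rt; then 1 M HCl, THF, 0 °C
Reagents that add atoms: none
Why: Saegusa–Ito oxidation: TMSOTf/Et3N silylates the three hydroxyls and forms the only possible enol silane (towards C2, since C6 is quaternary), Pd(OAc)2 should turn it into the C2=C3 enone by β-hydride elimination, and dilute acid removes the silyl ethers; no stereocentre is touched.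

Compound list
1 | 1,1-dimethoxyethene | C=C(OC)OC | starting material
2 | acetyl chloride | CC(=O)Cl | starting material
3 | 4,4-dimethoxybut-3-en-2-one | CC(=O)C=C(OC)OC | intermediate
4 | 1,1-dimethoxy-3-(trimethylsilyloxy)buta-1,3-diene | C=C(O[Si](C)(C)C)C=C(OC)OC | intermediate
5 | (9Z)-hexadec-9-enal | CCCCCC/C=C\CCCCCCCC=O | starting material
6 | (5S,13Z)-1,1-dimethoxy-5-(trimethylsilyloxy)icosa-1,13-dien-3-one | CCCCCC/C=C\CCCCCCC[C@H](O[Si](C)(C)C)CC(=O)C=C(OC)OC | intermediate
7 | (2S)-6-methoxy-2-[(8Z)-pentadec-8-en-1-yl]-2,3-dihydro-4H-pyran-4-one | CCCCCC/C=C\CCCCCCC[C@H]1CC(=O)C=C(OC)O1 | intermediate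
8 | acrylonitrile | C=CC#N | starting material
9 | 3-[(2S,6S)-2-methoxy-4-oxo-6-[(8Z)-pentadec-8-en-1-yl]oxan-2-yl]propanenitrile | CCCCCC/C=C\CCCCCCC[C@H]1CC(=O)C[C@](OC)(CCC#N)O1 | intermediate
10 | (1S,3S,5R)-6-imino-1-methoxy-3-[(8Z)-pentadec-8-en-1-yl]-2-oxabicyclo[3.3.1]nonan-5-ol | CCCCCC/C=C\CCCCCCC[C@H]2C[C@@]1(O)C[C@@](OC)(O2)CCC1=N | intermediate
11 | (1S,3S,5R)-5-hydroxy-1-methoxy-3-[(8Z)-pentadec-8-en-1-yl]-2-oxabicyclo[3.3.1]nonan-6-one | CCCCCC/C=C\CCCCCCC[C@H]2C[C@@]1(O)C[C@@](OC)(O2)CCC1=O | intermediate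
12 | (2R)-2-hydroxy-2-[(2S,10Z)-2-hydroxyheptadec-10-en-1-yl]cyclohexane-1,4-dione | CCCCCC/C=C\CCCCCCC[C@H](O)C[C@@]1(O)CC(=O)CCC1=O | intermediate
13 | (2R,4R)-2,4-dihydroxy-2-[(2S,10Z)-2-hydroxyheptadec-10-en-1-yl]cyclohexan-1-one | CCCCCC/C=C\CCCCCCC[C@H](O)C[C@@]1(O)C[C@H](O)CCC1=O | intermediate
14 | 1,4,6-tris(trimethylsilyloxy)cyclohex-1-ene bearing at C6 the (2S,10Z)-2-(trimethylsilyloxy)heptadec-10-en-1-yl chain, ring centres as in 13 | CCCCCC/C=C\CCCCCCC[C@H](O[Si](C)(C)C)C[C@@]1(O[Si](C)(C)C)C[C@H](O[Si](C)(C)C)CC=C1O[Si](C)(C)C | intermediate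
15 | (4S,6R)-4,6-bis(trimethylsilyloxy)-6-[(2S,10Z)-2-(trimethylsilyloxy)heptadec-10-en-1-yl]cyclohex-2-en-1-one | CCCCCC/C=C\CCCCCCC[C@H](O[Si](C)(C)C)C[C@@]1(O[Si](C)(C)C)C[C@H](O[Si](C)(C)C)C=CC1=O | intermediate
16 | (4S,6R)-4,6-dihydroxy-6-[(2S,10Z)-2-hydroxyheptadec-10-en-1-yl]cyclohex-2-en-1-one | CCCCCC/C=C\CCCCCCC[C@H](O)C[C@@]1(O)C[C@H](O)C=CC1=O | target

Total step count: 6
Longest linear sequence: 6 steps (1 → 3 → 4 → 7 → 12 → 13 → 16)

Steps most likely to fail

Step 4 (the step labelled as a proposed new method). The electron-rich vinylogous carbonate may resist single-electron reduction, or the β-alkoxy ketone 9 may expel methanol before the second reduction, so that no bridged ketal forms.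

Step 3. Control of the aldehyde face may be eroded by uncatalysed addition of this very reactive diene, or the ketene acetal may hydrolyse to the lactone during closure. The fallback sets out from 3 (with 5) and comes back at 7, replacing the catalytic silyl enol ether addition by a reagent-controlled boron aldol. The boron enolate of 3 ((−)-Ipc2BCl, Et3N, Et2O, −78 °C) is added to 5 and, after non-oxidative work-up, gives (5S,13Z)-5-hydroxy-1,1-dimethoxyicosa-1,13-dien-3-one F1. PPTS in benzene closes it to 7 with loss of methanol.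

Step 6. Enol silane formation next to the quaternary centre may be incomplete, palladium may isomerise the (Z)-alkene, or the C4 silyloxy group may be lost by elimination. The fallback sets out from 13 and comes back at 16, using isolable silyl ethers and a metal-free dehydrogenation. TESOTf/2,6-lutidine converts 13 into (2R,4R)-2,4-bis(triethylsilyloxy)-2-[(2S,10Z)-2-(triethylsilyloxy)heptadec-10-en-1-yl]cyclohexan-1-one F2. IBX (DMSO/toluene, 70 °C) dehydrogenates the ketone to (4S,6R)-4,6-bis(triethylsilyloxy)-6-[(2S,10Z)-2-(triethylsilyloxy)heptadec-10-en-1-yl]cyclohex-2-en-1-one F3. HF·pyridine in THF removes the silyl groups and gives 16.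

Further compounds
F1 | step 3 | (5S,13Z)-5-hydroxy-1,1-dimethoxyicosa-1,13-dien-3-one | CCCCCC/C=C\CCCCCCC[C@H](O)CC(=O)C=C(OC)OC
F2 | step 6 | (2R,4R)-2,4-bis(triethylsilyloxy)-2-[(2S,10Z)-2-(triethylsilyloxy)heptadec-10-en-1-yl]cyclohexan-1-one | CCCCCC/C=C\CCCCCCC[C@H](O[Si](CC)(CC)CC)C[C@@]1(O[Si](CC)(CC)CC)C[C@H](O[Si](CC)(CC)CC)CCC1=O
F3 | step 6 | (4S,6R)-4,6-bis(triethylsilyloxy)-6-[(2S,10Z)-2-(triethylsilyloxy)heptadec-10-en-1-yl]cyclohex-2-en-1-one | CCCCCC/C=C\CCCCCCC[C@H](O[Si](CC)(CC)CC)C[C@@]1(O[Si](CC)(CC)CC)C[C@H](O[Si](CC)(CC)CC)C=CC1=O
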